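Follow the protic impurity. Its charge is 50.0% of the starting material, and I assume each impurity takes one starting material, so that is the ceiling on the loss.

the same everywhere: starting material 0.97 M; protic impurity 0.485 M; catalyst 2.1 mol%
- grey: temperature 110 °C; the very flask that is asked about, followed so far
- teal: temperature 105 °C; run made earlier
- flask: temperature 110 °C; time 2.0 d

- grey (time / h: target / %, starting material / %): 2.50: 32.5, 17.6; 8.00: 33.5, 10.7; 15.0: 32.1, 10.8; 20.0: 30.8, 9.6; 30.0: 28.9, 8.9; 40.0: 27.1, 9.2
- teal (time / h: target / %, starting material / %): 2.50: 31.4, 20.5; 8.00: 36.1, 8.9; 15.0: 34.8, 9.7; 20.0: 34.6, 8.6; 30.0: 32.1, 8.0; 40.0: 32.0, 8.3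

(readings scatter by 0.5 percentage points)

- zeta: at 2.0 d take out 90% of the target then present, then wait 4.0 d
- beta: change nothing and wait 4.0 d more
- alpha: at 2.0 d raise the temperature by 10 K, then wait 4.0 d
- theta: at 2.0 d add catalyst, 100% of the amount charged, then wait 4.0 d

- removed target is counted in
- additions bring no volume worth counting

* target, in percent of the starting material first charged, at 2.0 d
* the option that brings most further target ("none" if no option brings more than 2 percentage points) (zeta / beta / alpha / theta / none)
* target present, with what was taken out counted in, in percent of the starting material first charged, after beta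
* target present, with what was taken out counted in, in percent of the starting material first charged, after theta

In the grey run the target loses 0.00640 h⁻¹ between its last readings. I carry that mean slope to 2.0 d and get 25.7%. The sum of target and starting material reads 50.1% at 2.50 h, so the loss looks close to the ceiling. But the sum reads 36.3% at 40.0 h, below the 50.0% that the ceiling spares, so I read the gap as partly an unseen partner in equilibrium, not as finished loss. I call everything unquenched the pool.

The same slope, run back to zero time, gives the target a share of 35.0% of a full pool. With the ceiling reached, that leaves 17.5%.

The weak link is that mean slope. Starting material at 2.50 h stands at twice its last reading, so I expect faster early loss than the line shows, and a higher share. I assume the pool is still whole at 2.50 h and take the share instead from the early sum, split as at 40.0 h: 37.4%. That gives 18.7%, my target floor: the share times what the ceiling spares.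

So I expect beta to end near the floor. I expect theta to end with it, since catalyst moves no equilibrium. Alpha looks worse, since the grey run holds less target than the teal run at 40.0 h. By my reckoning zeta banks 23.2% and leaves 10.0% in the flask, a total of 33.2%, so I choose zeta.

The forecast gives 25.8%, zeta, 14% for beta and 13.5% for theta, on the ground that “This suggests a live equilibrium with slow first-order loss, not dead catalyst.” My beta stands higher.

The flask gives 25.8%, zeta with 10 percentage points, 21.3% after beta and 21.3% after theta.

    starting material + catalyst ⇌ target + catalyst, rate k1*[starting material]*[catalyst] forward; the back reaction follows from the equilibrium constant (K = 2.90, k = 0.00200 M⁻¹ s⁻¹, Ea = 69.0 kJ mol⁻¹, ΔH = −58.0 kJ mol⁻¹)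
    target + catalyst ⇌ isomer of the product + catalyst, rate k2*[catalyst]*[target] forward; the back reaction follows from the equilibrium constant (K = 1.10, k = 0.0250 M⁻¹ s⁻¹, Ea = 72.0 kJ mol⁻¹, ΔH = −14.0 kJ mol⁻¹)
    starting material + protic impurity → quenched substrate (k = 7.00 × 10⁻⁵ M⁻¹ s⁻¹, Ea = 109 kJ mol⁻¹)
    isomer of the product + catalyst ⇌ starting material + catalyst, rate k4*[catalyst]*[isomer of the product] forward; the back reaction follows from the equilibrium constant (k = 0.00270 M⁻¹ s⁻¹, Ea = 96.0 kJ mol⁻¹)
    (constants at 110 °C)

In this flask at 48.0 h, the isomer of the product and the starting material relax by their own step alone with a half-life of 0.836 h. Quenching takes starting material with a half-life of 22 h, far longer. The target holds 41.1% of the pool at 48.0 h and 40.9% at 480 h, when quenched substrate stands at 50.0% and target at 20.5%, above the floor. The flask left until 8.0 d has 49.1% quenched substrate, 1.8% of its own charge of protic impurity left and, above the floor, 20.8% target.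

The data were generated by integration with constants of no real substance.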